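**Plan**

1. Numbering used here: ring A is O1–C2(=O)–C3(butyl)=C4(Br)–C5(spiro); ring B is C6(spiro)–O7–C8(=O)–C9(side chain)=C10(Br); the cyclobutane is C5–C6–C11(H)Br–C12(H)Br.
2. Retrosynthesis: remove the acetate and return C1′ to a ketone, then cut C3–C4 and C9–C10 (two Dieckmann closures) and the acyl C–O bonds O1–C2 and O7–C8, which leaves a C2-symmetric dimethyl 1,2-dihydroxycyclobutane-1,2-dicarboxylate.
3. The tertiary C5–O and C6–O bonds go back to C–H (Rubottom oxidation of exocyclic enol ethers); C4 and C10 go back to two formyl carbons, and these to the ends of a cyclohexadiene (ozonolysis).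
4. Last cuts: C5–C6 together with C11–Br and C12–Br, all made when Br2 adds to cyclooctatetraene and the dibromotriene closes across the ring. The enabling feature is the cyclobutane C5–C6–C11–C12 with a trans C11H(Br)–C12H(Br) edge whose neighbours C5 and C6 each carry exactly one exocyclic carbon (C4, C10).
5. Forward order: cyclobutane first (fused to a cyclohexadiene that is then cut away), butenolide rings A and B closed together late, side chain adjusted last.
6. Stereochemistry: C11/C12 trans from anti addition of bromine; C5/C6 from peracid attack anti to each neighbouring bromine; C1′ from CBS reduction; absolute configuration of the core from resolution of the diol diester.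

Key step: step 1

Remark on the chemistry: every compound from the key step up to the resolution is racemic and is drawn as the enantiomer that leads to the target; the enol ether geometry of the step 3 product has no stereochemical consequence and the Z,Z isomer is drawn.

Step 1
Reactants: 1 cyclooctatetraene; 2 bromine
Product: 4 rac-(1S,6R,7R,8R)-7,8-dibromobicyclo[4.2.0]octa-2,4-diene, via rac-(7R,8R)-7,8-dibromocycloocta-1,3,5-triene 3 (not isolated)
Conditions: Br2 (1.0 equiv), CH2Cl2, −70 °C, then warm to 0 °C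
Reagents that add atoms: bromine (2), BrBr
Why: Electrophilic bromine addition followed by a thermal 6π electrocyclisation (valence isomerisation of a cycloocta-1,3,5-triene): Br2 attacks one alkene of the tub-shaped tetraene to give a bromohomotropylium ion pair, bromide is captured at the carbon next to the CHBr carbon, and any cis-dibromide should revert through the ion pair so that material funnels through trans-triene 3. The closest known reaction type is the halogenation of cyclooctatetraene to its bicyclic dihalides. The triene termini C1 and C6 then join by a thermally allowed disrotatory 6π closure, a single σ-bond that creates the cyclobutane and the cyclohexadiene at once and, from the all-Z triene, can only give the cis ring fusion. The two CHBr centres should come out trans because bromide enters anti to the first bromine; they are the only stereocentres of 4 that persist, the cis-fused CH centres being erased in step 3. The step needs clean 1,2-mono-addition, which the 1:1 stoichiometry and the low temperature should secure against further bromination of the product diene. The two C–Br bonds and the new C–C bond are the future C11–Br, C12–Br and C5–C6 bonds of the target.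

Step 2
Reactants: 4 rac-(1S,6R,7R,8R)-7,8-dibromobicyclo[4.2.0]octa-2,4-diene
Product: 5 rac-(1R,2S,3R,4R)-3,4-dibromocyclobutane-1,2-dicarbaldehyde (cis-dialdehyde, trans-dibromide)
Conditions: O3, CH2Cl2, −78 °C; then Me2S, −78 °C → rt; used crude and cold
Reagents that add atoms: ozone, [O-][O+]=O
Why: Ozonolysis with reductive work-up (Criegee mechanism) cleaves both alkenes of the cyclohexadiene, excising C3–C4 as glyoxal and leaving C2 and C5 as formyl groups on the intact dibromocyclobutane, while the saturated C–Br bonds are inert to ozone and no base is present that could trigger β-elimination of HBr.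

Step 3
Reactants: 5 rac-(1R,2S,3R,4R)-3,4-dibromocyclobutane-1,2-dicarbaldehyde
Product: 6 rac-(3R,4R)-3,4-dibromo-1,2-bis[(tert-butyldimethylsilyloxy)methylidene]cyclobutane (Z,Z isomer drawn)
Conditions: Et3N (4 equiv), TBSOTf (2.4 equiv), CH2Cl2, −78 → −20 °C; cold NaHCO3 work-up, used at once
Reagents that add atoms: tert-butyldimethylsilyl trifluoromethanesulfonate, CC(C)(C)[Si](C)(C)OS(=O)(=O)C(F)(F)F
Why: Soft enolisation (silyl triflate/amine silyl enol ether formation) of the α-branched aldehydes, in which O-silylation precedes deprotonation and should outrun E1cB loss of the β-bromide at low temperature, turns both ring-fusion carbons into sp2 centres and so deliberately erases their cis relationship.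

Step 4
Reactants: 6 rac-(3R,4R)-3,4-dibromo-1,2-bis[(tert-butyldimethylsilyloxy)methylidene]cyclobutane
Product: 7 rac-(1R,2R,3R,4R)-3,4-dibromo-1,2-bis(tert-butyldimethylsilyloxy)cyclobutane-1,2-dicarbaldehyde
Conditions: mCPBA (2.2 equiv), NaHCO3, CH2Cl2, −20 → 0 °C
Reagents that add atoms: 3-chloroperoxybenzoic acid, OOC(=O)c1cccc(Cl)c1
Why: Rubottom oxidation, in which the peracid should attack each exocyclic enol ether on the ring face anti to the adjacent C–Br bond and 1,4-silyl shift unmasks the aldehyde, so that C1 receives oxygen anti to Br at C4 and C2, now also shielded by the first siloxy group, receives oxygen anti to Br at C3 (the all-trans O/Br/Br/O array of the target), while the silyl ethers block α-ketol ring expansion of the hydroxycyclobutanecarbaldehyde.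

Step 5
Reactants: 7 rac-(1R,2R,3R,4R)-3,4-dibromo-1,2-bis(tert-butyldimethylsilyloxy)cyclobutane-1,2-dicarbaldehyde
Product: 8 rac-(1R,2R,3R,4R)-3,4-dibromo-1,2-bis(tert-butyldimethylsilyloxy)cyclobutane-1,2-dicarboxylic acid
Conditions: NaClO2, NaH2PO4, 2-methyl-2-butene, t-BuOH/H2O, 0 °C → rt
Reagents that add atoms: sodium chlorite, [Na+].[O-]Cl=O
Why: Pinnick oxidation converts the hindered, non-enolisable aldehydes into acids under buffered conditions that leave silyl ethers, alkyl bromides and all stereocentres untouched.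

Step 6
Reactants: 8 rac-(1R,2R,3R,4R)-3,4-dibromo-1,2-bis(tert-butyldimethylsilyloxy)cyclobutane-1,2-dicarboxylic acid
Product: 10 rac-dimethyl (1R,2R,3R,4R)-3,4-dibromo-1,2-dihydroxycyclobutane-1,2-dicarboxylate, via bis-TBS dimethyl ester 9 (not isolated)
Conditions: TMSCHN2, PhMe/MeOH, 0 °C; evaporate; then 48% aq. HF, MeCN, rt
Reagents that add atoms: trimethylsilyldiazomethane, C[Si](C)(C)C=[N+]=[N-]
Why: Diazoalkane esterification methylates the hindered acids without base or iodide (either of which would endanger the vicinal dibromide), and fluoride-mediated desilylation then frees the two tertiary alcohols without touching esters or bromides.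

Step 7
Reactants: 10 rac-dimethyl (1R,2R,3R,4R)-3,4-dibromo-1,2-dihydroxycyclobutane-1,2-dicarboxylate
Product: 11 dimethyl (1R,2R,3R,4R)-3,4-dibromo-1,2-dihydroxycyclobutane-1,2-dicarboxylate (single enantiomer)
Conditions: preparative HPLC, amylose tris(3,5-dimethylphenylcarbamate) stationary phase, hexane/i-PrOH
Reagents that add atoms: none
Why: Chromatographic resolution on a polysaccharide chiral stationary phase is placed at the first robust, configurationally fixed C2-symmetric intermediate, and the (1R,2R,3R,4R) antipode is to be identified by anomalous-dispersion X-ray analysis of the bromine atoms before it is carried on.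

Step 8
Reactants: 11 dimethyl (1R,2R,3R,4R)-3,4-dibromo-1,2-dihydroxycyclobutane-1,2-dicarboxylate; 12 hexanoyl chloride
Product: 13 dimethyl (1R,2R,3R,4R)-3,4-dibromo-1-(hexanoyloxy)-2-hydroxycyclobutane-1,2-dicarboxylate
Conditions: hexanoyl chloride (1.0 equiv), pyridine, DMAP (0.1 equiv), CH2Cl2, 0 °C → rt; recovered 11 recycled
Reagents that add atoms: hexanoyl chloride (12), CCCCCC(Cl)=O
Why: Nucleophile-catalysed acylation of a tertiary α-hydroxy ester, in which the two hydroxyls are homotopic so either gives the same mono-ester, and limiting acyl chloride together with the extra crowding after the first acylation should favour mono- over bis-acylation.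

Step 9
Reactants: 13 dimethyl (1R,2R,3R,4R)-3,4-dibromo-1-(hexanoyloxy)-2-hydroxycyclobutane-1,2-dicarboxylate; 14 ethyl 3-oxohexanoate
Product: 15 dimethyl (1R,2R,3R,4R)-3,4-dibromo-1-(hexanoyloxy)-2-[(3-oxohexanoyl)oxy]cyclobutane-1,2-dicarboxylate
Conditions: ethyl 3-oxohexanoate (5 equiv), DMAP (0.3 equiv), PhMe, reflux, 4 Å molecular sieves (EtOH removal)
Reagents that add atoms: ethyl 3-oxohexanoate (14), CCCC(=O)CC(=O)OCC
Why: β-Keto ester transacylation through an acylketene, in which the keto ester loses ethanol to butanoylketene and this neutral, highly reactive acylating agent should capture the remaining hindered tertiary alcohol.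

Step 10
Reactants: 15 dimethyl (1R,2R,3R,4R)-3,4-dibromo-1-(hexanoyloxy)-2-[(3-oxohexanoyl)oxy]cyclobutane-1,2-dicarboxylate
Product: 17 (5S,6S,11R,12R)-11,12-dibromo-9-butanoyl-3-butyl-4,10-dihydroxy-1,7-dioxadispiro[4.0.4.2]dodeca-3,9-diene-2,8-dione, via ring A spirotetronic acid 16 (not isolated)
Conditions: LiN(SiMe3)2 (4.5 equiv), THF, −78 °C → rt; then 1 M HCl
Reagents that add atoms: none
Why: Double Dieckmann condensation to two tetronic acids, in which the hexanoate enolate closes ring A by 5-exo-trig attack on the geminal methyl ester at low temperature, the β-keto ester enolate closes ring B on warming (Lacey–Dieckmann), formation of the stabilised tetronate anions drives both, 5-ring closure onto the geminal ester should beat 6-ring closure onto the vicinal ester or SN2 at the cyclobutyl C–Br, and the quaternary spiro centres cannot epimerise.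

Step 11
Reactants: 17 (5S,6S,11R,12R)-11,12-dibromo-9-butanoyl-3-butyl-4,10-dihydroxy-1,7-dioxadispiro[4.0.4.2]dodeca-3,9-diene-2,8-dione
Product: 18 (5S,6S,11R,12R)-4,10,11,12-tetrabromo-9-butanoyl-3-butyl-1,7-dioxadispiro[4.0.4.2]dodeca-3,9-diene-2,8-dione
Conditions: (COBr)2 (3 equiv), DMF (cat.), CH2Cl2, 0 °C → rt; non-aqueous work-up
Reagents that add atoms: oxalyl bromide, BrC(=O)C(Br)=O
Why: Vilsmeier-type deoxybromination of the vinylogous acids, in which O-activation as the iminium ether and addition–elimination of bromide at C4 and C10 gives the two vinylic C–Br bonds, the ring oxygen of the 3-acyl tetronic acid being expected to be replaced as in cyclic 2-acyl-1,3-diones.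

Step 12
Reactants: 18 (5S,6S,11R,12R)-4,10,11,12-tetrabromo-9-butanoyl-3-butyl-1,7-dioxadispiro[4.0.4.2]dodeca-3,9-diene-2,8-dione
Product: 19 (5S,6S,11R,12R)-4,10,11,12-tetrabromo-3-butyl-9-[(1R)-1-hydroxybutyl]-1,7-dioxadispiro[4.0.4.2]dodeca-3,9-diene-2,8-dione
Conditions: (S)-1-methyl-3,3-diphenyltetrahydro-1H,3H-pyrrolo[1,2-c][1,3,2]oxazaborole ((S)-Me-CBS, 0.5 equiv), catecholborane (1.5 equiv), PhMe/CH2Cl2, −78 °C; MeOH, then pH 7 buffer
Reagents that add atoms: none
Why: Corey–Bakshi–Shibata reduction, in which the tetrasubstituted alkenyl group acts as the large and n-propyl as the small substituent so that the (S)-oxazaborolidine should deliver hydride to give the (1′R)-carbinol under catalyst control, while catecholborane at −78 °C should reduce only the catalyst-activated ketone and leave lactones and vinylic bromides alone.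

Step 13
Reactants: 19 (5S,6S,11R,12R)-4,10,11,12-tetrabromo-3-butyl-9-[(1R)-1-hydroxybutyl]-1,7-dioxadispiro[4.0.4.2]dodeca-3,9-diene-2,8-dione
Product: 20 (5S,6S,11R,12R)-9-[(1R)-1-acetoxybutyl]-4,10,11,12-tetrabromo-3-butyl-1,7-dioxadispiro[4.0.4.2]dodeca-3,9-diene-2,8-dione (CNP0268004.1)
Conditions: Ac2O (1.5 equiv), Sc(OTf)3 (2 mol %), MeCN, −20 °C
Reagents that add atoms: acetic anhydride, CC(=O)OC(C)=O
Why: Lewis acid-catalysed acetylation of the secondary alcohol proceeds with retention at C1′ and without amine nucleophiles, which spares the electrophilic 4-bromobutenolides.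

**Compound list**

1 | cyclooctatetraene | C1=CC=CC=CC=C1 | starting material
2 | bromine | BrBr | starting material
3 | rac-(7R,8R)-7,8-dibromocycloocta-1,3,5-triene (trans-dibromide; not isolated) | Br[C@H]1[C@H](Br)/C=C\C=C/C=C\1 | intermediate
4 | rac-(1S,6R,7R,8R)-7,8-dibromobicyclo[4.2.0]octa-2,4-diene (trans-dibromide, cis ring fusion) | Br[C@H]1[C@H](Br)[C@@H]2C=CC=C[C@H]12 | intermediate
5 | rac-(1R,2S,3R,4R)-3,4-dibromocyclobutane-1,2-dicarbaldehyde | O=C[C@@H]1[C@@H](Br)[C@H](Br)[C@@H]1C=O | intermediate
6 | rac-(3R,4R)-3,4-dibromo-1,2-bis[(tert-butyldimethylsilyloxy)methylidene]cyclobutane (Z,Z drawn) | CC(C)(C)[Si](C)(C)O/C=C1\[C@@H](Br)[C@H](Br)/C1=C\O[Si](C)(C)C(C)(C)C | intermediate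
7 | rac-(1R,2R,3R,4R)-3,4-dibromo-1,2-bis(tert-butyldimethylsilyloxy)cyclobutane-1,2-dicarbaldehyde | O=C[C@@]1(O[Si](C)(C)C(C)(C)C)[C@@H](Br)[C@H](Br)[C@@]1(C=O)O[Si](C)(C)C(C)(C)C | intermediate
8 | rac-(1R,2R,3R,4R)-3,4-dibromo-1,2-bis(tert-butyldimethylsilyloxy)cyclobutane-1,2-dicarboxylic acid | OC(=O)[C@@]1(O[Si](C)(C)C(C)(C)C)[C@@H](Br)[C@H](Br)[C@@]1(C(O)=O)O[Si](C)(C)C(C)(C)C | intermediate
9 | rac-dimethyl (1R,2R,3R,4R)-3,4-dibromo-1,2-bis(tert-butyldimethylsilyloxy)cyclobutane-1,2-dicarboxylate (not isolated) | COC(=O)[C@@]1(O[Si](C)(C)C(C)(C)C)[C@@H](Br)[C@H](Br)[C@@]1(C(=O)OC)O[Si](C)(C)C(C)(C)C | intermediate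
10 | rac-dimethyl (1R,2R,3R,4R)-3,4-dibromo-1,2-dihydroxycyclobutane-1,2-dicarboxylate (racemate) | COC(=O)[C@@]1(O)[C@@H](Br)[C@H](Br)[C@@]1(C(=O)OC)O | intermediate
11 | dimethyl (1R,2R,3R,4R)-3,4-dibromo-1,2-dihydroxycyclobutane-1,2-dicarboxylate (single enantiomer) | COC(=O)[C@@]1(O)[C@@H](Br)[C@H](Br)[C@@]1(C(=O)OC)O | intermediate
12 | hexanoyl chloride | CCCCCC(Cl)=O | starting material
13 | dimethyl (1R,2R,3R,4R)-3,4-dibromo-1-(hexanoyloxy)-2-hydroxycyclobutane-1,2-dicarboxylate | COC(=O)[C@@]1(OC(=O)CCCCC)[C@@H](Br)[C@H](Br)[C@@]1(C(=O)OC)O | intermediate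
14 | ethyl 3-oxohexanoate | CCCC(=O)CC(=O)OCC | starting material
15 | dimethyl (1R,2R,3R,4R)-3,4-dibromo-1-(hexanoyloxy)-2-[(3-oxohexanoyl)oxy]cyclobutane-1,2-dicarboxylate | COC(=O)[C@@]1(OC(=O)CCCCC)[C@@H](Br)[C@H](Br)[C@@]1(C(=O)OC)OC(=O)CC(=O)CCC | intermediate
16 | methyl (1R,2R,3R,4S)-2,3-dibromo-7-butyl-8-hydroxy-6-oxo-1-[(3-oxohexanoyl)oxy]-5-oxaspiro[3.4]oct-7-ene-1-carboxylate (ring A closed; not isolated) | CCCCC1=C(O)[C@@]2(OC1=O)[C@@H](Br)[C@H](Br)[C@@]2(C(=O)OC)OC(=O)CC(=O)CCC | intermediate
17 | (5S,6S,11R,12R)-11,12-dibromo-9-butanoyl-3-butyl-4,10-dihydroxy-1,7-dioxadispiro[4.0.4.2]dodeca-3,9-diene-2,8-dione | CCCCC1=C(O)[C@@]2(OC1=O)[C@@H](Br)[C@H](Br)[C@@]21OC(=O)C(C(=O)CCC)=C1O | intermediate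
18 | (5S,6S,11R,12R)-4,10,11,12-tetrabromo-9-butanoyl-3-butyl-1,7-dioxadispiro[4.0.4.2]dodeca-3,9-diene-2,8-dione | CCCCC1=C(Br)[C@@]2(OC1=O)[C@@H](Br)[C@H](Br)[C@@]21OC(=O)C(C(=O)CCC)=C1Br | intermediate
19 | (5S,6S,11R,12R)-4,10,11,12-tetrabromo-3-butyl-9-[(1R)-1-hydroxybutyl]-1,7-dioxadispiro[4.0.4.2]dodeca-3,9-diene-2,8-dione | CCCCC1=C(Br)[C@@]2(OC1=O)[C@@H](Br)[C@H](Br)[C@@]21OC(=O)C([C@@H](CCC)O)=C1Br | intermediate
20 | (5S,6S,11R,12R)-9-[(1R)-1-acetoxybutyl]-4,10,11,12-tetrabromo-3-butyl-1,7-dioxadispiro[4.0.4.2]dodeca-3,9-diene-2,8-dione (CNP0268004.1) | CCCCC1=C(Br)[C@@]2(OC1=O)[C@@H](Br)[C@H](Br)[C@@]21OC(=O)C([C@@H](CCC)OC(C)=O)=C1Br | target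

**Totals**

Total step count: 13. Longest linear sequence: 13 steps (fully linear from cyclooctatetraene).

**Steps most likely to fail**

Step 3. The β-bromo aldehyde may lose HBr by E1cB elimination, or the electron-rich silyl enol ether may ionise its allylic C–Br bond, before oxidation can take place. The fallback sets out from 5 and returns at 10. The enol is trapped instead as a much less electron-rich enol ester under acid catalysis (isopropenyl acetate, cat. TsOH), giving the bis(enol acetate) F1; enol esters are known to tolerate an allylic bromide. Peracid oxidation with acid-promoted acetyl shift (enol ester epoxide rearrangement, ring C–O bond retained, attack again anti to each bromine) should give the bis(α-acetoxy aldehyde) F2. Pinnick oxidation then gives the diacetoxy diacid F3, trimethylsilyldiazomethane gives the diacetoxy dimethyl ester F4, and acid methanolysis (HCl, MeOH) of the acetates returns diol diester 10.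

Step 11. On the 3-acyl tetronic acid of ring B, bromide may enter at the exocyclic acyl carbon instead of C10, and the doubly activated vinylic bromide may hydrolyse on work-up. The fallback sets out from 11 and returns at 18, building ring B as a second 3-butyl ring and oxidising its side chain afterwards. Both hydroxyls are acylated with excess 12 to the bis-hexanoate F5. Double Dieckmann condensation (LiN(SiMe3)2) gives the C2-symmetric bis(3-butyl tetronic acid) F6, and oxalyl bromide/DMF, now on two simple 3-alkyl tetronic acids, gives the bis(3-butyl-4-bromobutenolide) F7. Wohl–Ziegler bromination (NBS, dibenzoyl peroxide, PhCF3, reflux, substoichiometric) at the activated C1′ methylene of one of the two homotopic butyl chains gives the 1′-bromide F8 as both epimers. Silver-assisted hydrolysis (AgNO3, aqueous acetone) gives the 1′-alcohol F9, and Dess–Martin oxidation converges both epimers on ketone 18.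

Step 12. Hydride may be delivered in the conjugate sense with expulsion of bromide from C10, or facial control by the catalyst may be weak because the ketone is twisted out of the alkene plane. The fallback sets out from 18 and returns at 19, giving up reagent control. Luche reduction (NaBH4, CeCl3·7H2O, MeOH, −78 °C) for clean 1,2-delivery should give 19 together with the (1′S)-epimeric alcohol F10. The epimers are separated by chromatography, and F10 is returned to 18 by Dess–Martin oxidation and recycled.

Further compounds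
F1 | step 3 | rac-[(3R,4R)-3,4-dibromocyclobutane-1,2-diylidene]bis(methanylylidene) diacetate (bis(enol acetate), Z,Z drawn) | CC(=O)O/C=C1\[C@@H](Br)[C@H](Br)/C1=C\OC(C)=O
F2 | step 3 | rac-(1R,2R,3R,4R)-3,4-dibromo-1,2-diformylcyclobutane-1,2-diyl diacetate | O=C[C@@]1(OC(C)=O)[C@@H](Br)[C@H](Br)[C@@]1(C=O)OC(C)=O
F3 | step 3 | rac-(1R,2R,3R,4R)-1,2-diacetoxy-3,4-dibromocyclobutane-1,2-dicarboxylic acid | OC(=O)[C@@]1(OC(C)=O)[C@@H](Br)[C@H](Br)[C@@]1(C(O)=O)OC(C)=O
F4 | step 3 | rac-dimethyl (1R,2R,3R,4R)-1,2-diacetoxy-3,4-dibromocyclobutane-1,2-dicarboxylate | COC(=O)[C@@]1(OC(C)=O)[C@@H](Br)[C@H](Br)[C@@]1(C(=O)OC)OC(C)=O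
F5 | step 11 | dimethyl (1R,2R,3R,4R)-3,4-dibromo-1,2-bis(hexanoyloxy)cyclobutane-1,2-dicarboxylate | COC(=O)[C@@]1(OC(=O)CCCCC)[C@@H](Br)[C@H](Br)[C@@]1(C(=O)OC)OC(=O)CCCCC
F6 | step 11 | (5S,6S,11R,12R)-11,12-dibromo-3,9-dibutyl-4,10-dihydroxy-1,7-dioxadispiro[4.0.4.2]dodeca-3,9-diene-2,8-dione | CCCCC1=C(O)[C@@]2(OC1=O)[C@@H](Br)[C@H](Br)[C@@]21OC(=O)C(CCCC)=C1O
F7 | step 11 | (5S,6S,11R,12R)-4,10,11,12-tetrabromo-3,9-dibutyl-1,7-dioxadispiro[4.0.4.2]dodeca-3,9-diene-2,8-dione | CCCCC1=C(Br)[C@@]2(OC1=O)[C@@H](Br)[C@H](Br)[C@@]21OC(=O)C(CCCC)=C1Br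
F8 | step 11 | (5S,6S,11R,12R)-4,10,11,12-tetrabromo-9-(1-bromobutyl)-3-butyl-1,7-dioxadispiro[4.0.4.2]dodeca-3,9-diene-2,8-dione (both C1′ epimers) | CCCCC1=C(Br)[C@@]2(OC1=O)[C@@H](Br)[C@H](Br)[C@@]21OC(=O)C(C(Br)CCC)=C1Br
F9 | step 11 | (5S,6S,11R,12R)-4,10,11,12-tetrabromo-3-butyl-9-(1-hydroxybutyl)-1,7-dioxadispiro[4.0.4.2]dodeca-3,9-diene-2,8-dione (both C1′ epimers) | CCCCC1=C(Br)[C@@]2(OC1=O)[C@@H](Br)[C@H](Br)[C@@]21OC(=O)C(C(O)CCC)=C1Br
F10 | step 12 | (5S,6S,11R,12R)-4,10,11,12-tetrabromo-3-butyl-9-[(1S)-1-hydroxybutyl]-1,7-dioxadispiro[4.0.4.2]dodeca-3,9-diene-2,8-dione | CCCCC1=C(Br)[C@@]2(OC1=O)[C@@H](Br)[C@H](Br)[C@@]21OC(=O)C([C@H](CCC)O)=C1Br
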